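## Structural features

The target is a bicyclic diterpenoid methyl ester of the labdane type in the enantiomeric (ent) series, (1S,4R,5S,9R,10S) by CIP analysis of the SMILES. It is a trans-fused decalin (ring A = C1–C5 and C10, ring B = C5–C10) with a (2E)-3-methylpenta-2,4-dienyl chain on C9, an exocyclic methylene on C8, a methyl and a methyl ester on C4, a methyl on C10 and an acetate on C1. Five stereocentres crowd around the quaternary C10: C1, C5 and C9 are bonded to it, and the quaternary C4 is bonded to C5. The C10 methyl, the axial C4 ester, the equatorial C1 acetate and the equatorial C9 chain lie on one face; 1-H, 5-H and 9-H are the axial hydrogens of the other face. The fragile groups are the conjugated terminal diene (acid, radicals, hydrogenation), the 8(17)-alkene (acid-promoted migration), the 12E geometry and the secondary acetate (strong base, hydride). The real difficulty is the absolute configuration of C10 with oxygen on the neighbouring C1, a C9 substituent that is peri to the C1 oxygen, and the axial ester at C4. The key step uses the fact that C10 and its methyl sit between oxygenated C1 and a ring B whose C8 is sp2. Ring B (C5–C10, oxygen at C6, C8 and C9) is the image of 2-methoxy-6-methyl-1,4-benzoquinone with C5=C10 as its methyl-bearing alkene, and C1–C4 (oxygen on C1, carboxyl on C4) is the image of a glutaconate dienolate.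

## Logic of the disconnections

22 ⇒ 21 ⇒ 20. The acyl C–O bond at C1 is cut, and the hydroxyl of 21 is then masked as the silyl ether of 20. An acetate cannot survive the two amide-base steps that precede it, so the oxygen travels as a robust ether. The demand is a desilylation that spares the triene and an acylation of a hindered equatorial hydroxyl.

20 ⇒ 19. The C4–C18 bond is cut. C4 is α to the ester and the axial C10 methyl shields one face of the enolate, so a methylation should give the required quaternary centre. Placing it late keeps the ester equatorial (unable to lactonise onto C6) while ring B is oxygenated. The demand is full enolisation of a hindered ester and attack anti to C20.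

19 ⇒ 18. The C8=C17 bond is cut to a C8 ketone. The ketone is the handle for everything done at C9, and methylenation of it is routine.

18 ⇒ 16 ⇒ 12 + 15. The C9–C11 bond is cut, after re-introducing the C6=C7 alkene (16). With that alkene in place C9 is the only sp3 α-carbon of the C8 ketone, so the enolate of 12 is regiodefined. The demand is C-alkylation at a neopentyl carbon and a later thermodynamic correction of C9 (through 17), which is possible because C9 stays α to the ketone.

15 ⇒ 14 ⇒ 13. The C–Br bond and then one H2 are removed, which leads to a commercial enynol that already carries the E trisubstituted alkene.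

12 ⇒ 11 ⇒ 10. The O–Si bond is cut, and then an oxygen is put back on C9. 10 is the α-ketol that a carbonyl transposition of the ring B system delivers, so the C9 oxygen only has to be removed reductively.

10 ⇒ 9 ⇒ 8. The C6=C7/C8=O enone and the C1 and C9 carbinols are traced to the triketone 8 through the triol 9. One hydride reduction sets C1 and prepares the enol ether for hydrolytic transposition. The demand is 1,2-reduction of three different ketones without touching the ester, and axial hydride delivery at C1.

8 ⇒ 7. A C2=C3 alkene is re-introduced. This is the alkene the cycloaddition leaves behind.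

7 ⇒ 6 ⇒ 5 ⇒ 2 + 4. The C1–C10 and C4–C5 bonds are cut in a [4+2] sense, after inverting C5 (6) and restoring the mixed ketal at C1 (5). This removes ring A, the quaternary centre and all of the C1–C4 functionality in one operation. The demands are site selectivity for the methyl-bearing alkene of 2, bonding of the ester-bearing terminus of 4 to C5, and facial control at C10. Two refinements are built in. 4 carries a tert-butyldimethylsilyl instead of a trimethylsilyl group, so that it can be isolated and transfers silicon less readily. The Lewis acid is a chelating one, because only binding at O9 together with the methoxy oxygen polarises 2 in the required sense.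

2 ⇒ 1 and 4 ⇒ 3. Two C=O bonds (para-oxidation) and one O–Si bond are cut, which leads to two commercial compounds.

## Other disconnections considered

Alternative 1: The cut runs through C4–C5 and C9–C10 and opens both rings to the acyclic β-keto ester A1 (methyl (6E,10E)-12-acetoxy-5-(tert-butyldimethylsilyloxy)-2,6,10-trimethyl-3-oxododeca-6,10-dienoate). In the forward sense Mn(OAc)3 (trivalent manganese) would generate the C4 radical, two 6-endo closures would form C4–C5 and C9–C10, and Cu(OAc)2 (divalent copper) would oxidise the tertiary C8 radical to the exocyclic alkene of A2 (the 3-oxo trans-decalin with axial C1 silyl ether and C11 acetate).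
- In favour: two rings, four stereocentres and both quaternary carbons arise in one step. C4 is formed with methyl and axial ester already in place, and the C8 methylene appears directly.
- Against: the C1 oxygen would emerge axial, the wrong way round, and would have to be inverted by oxidation and reduction. The C3 ketone must be excised. The β-silyloxy ketone of A1 can eliminate under the acidic oxidising medium. The alkene-forming termination can give regioisomers. The absolute configuration must be carried in from a separately made C1 carbinol, and the side chain still has to be built from C11.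
- Comparison: on structure it is the better plan for C4 and C8=C17, which the chosen route reaches only by a late methylation (step 13) and a Wittig reaction (step 12). On mechanism, the radical cascade has diastereocontrol only relative to C1, whereas the chosen route sets C10 by a catalyst and repairs C5, C9 and C4 thermodynamically or by substrate control. On step economy the two are comparable once C1 inversion, C3 deoxygenation and chain extension are counted.

Alternative 2: The cut runs through C5–C6 and C9–C10 and keeps ring A as the enone A3 (dimethyl 3-methyl-4-oxocyclohex-2-ene-1,1-dicarboxylate). In one pot a chiral oxazaborolidinium would add the two-carbon donor A4 (trimethyl(vinyloxy)silane) to C5. The resulting C1 silyl enol ether would then be allylated at C10 by [Ir(cod)Cl]2 and a chiral phosphoramidite with the carbonate A5 ((E)-5-(4-methoxybenzyloxy)pent-2-enyl methyl carbonate) at its substituted terminus, giving A6 (the ring A ketone with the C6–C7 aldehyde arm and the branched C9 unit).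
- In favour: C5, C10 and C9 would all be set under catalyst control, and C8, C17, C11 and C12 arrive in the same operation. No late alkylation at a neopentyl carbon is needed.
- Against: allylation of a tetrasubstituted silyl enol ether to a quaternary carbon next to a new tertiary one, with an aldehyde present, is a demanding combination. Ring B is still open afterwards, the C1 ketone must be reduced, and the two C4 esters must be told apart to make one of them a methyl. The chain must also be grown from C12.
- Comparison: it is the better plan for C9, which it fixes kinetically and absolutely, whereas the chosen route relies on equilibration (step 11). It equals the chosen plan in needing one enantioselective event for C10. It is weaker on structure, because its key step closes no ring, and on step economy after the key step.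

Alternative 3: The cut is at C9–C10, formed by a 1,2-shift. The precursor is the trans-hydrindane epoxy carbinol A7 (methyl 7-(tert-butyldimethylsilyloxy)-1-hydroxy-4,7a-dimethyl-1-(oxiran-2-yl)octahydro-1H-indene-4-carboxylate). BF3·OEt2 would open the epoxide, C10 would migrate from C8 to C9 with inversion at C9, and the five-membered ring would become ring B of A8 (the C8 ketone with a C9 hydroxymethyl, C1 silyl ether and C4 ester).
- In favour: the shift is stereospecific, so C9 is set without recourse to equilibration. The C8 ketone and a C11 handle arrive together, and the reaction class is dependable.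
- Against: A7 already contains all four ring A stereocentres on a trans-hydrindane, which is at least as hard to make as the decalin itself. C7 can migrate in competition with C10. A8 is an aldol that can undergo retro-aldol cleavage or dehydration, and C11 must still be joined to C12.
- Comparison: as a single step it is more certain than the cycloaddition of the chosen route, and it ends at the same kind of C8 ketone (compare 18), so the two are equal from there on. It is weaker because the key step adds no ring and no absolute stereocontrol, which moves the whole stereochemical problem into the precursor and lengthens the route.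

Key step: step 3

Remarks on the chemistry (assumptions):
- Labdane numbering is used for every intermediate (C11–C16 chain with C16 on C13, C17 on C8, C18 and C19 on C4, C20 on C10). "Methyl face" means the face of the bicycle that carries C20, and "H face" the opposite one.
- (E)-3-Methylpent-2-en-4-yn-1-ol is taken to be commercially available as the pure E isomer.
- The ketene acetal geometry of 4, the ketal carbon of 5 and the C6 and C9 carbinol centres of 9 and 10 do not affect the outcome. Where a SMILES fixes them it shows the isomer expected from attack anti to C20.
- The (S)-ligand in step 3 is assigned from a chelate model only.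

## Route

Step 1
Reactants: 1 2-methoxy-6-methylphenol
Product: 2 2-methoxy-6-methyl-1,4-benzoquinone
Conditions: O2 (1 atm), Co(salen) (5 mol%), DMF, rt
Reagents that add atoms: dioxygen, O=O
Why: Cobalt–salen aerobic para-oxidation of a 2,6-disubstituted phenol; both ortho positions are blocked, so the phenoxyl radical is oxygenated at the free para carbon and collapses to the para-quinone.

Step 2
Reactants: 3 dimethyl (E)-glutaconate
Product: 4 methyl (2E)-5-(tert-butyldimethylsilyloxy)-5-methoxypenta-2,4-dienoate
Conditions: LiN(i-Pr)2 (1.1 equiv), THF, −78 °C (inverse addition); t-BuMe2SiCl, DMPU, −78 °C → rt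
Reagents that add atoms: tert-butyldimethylsilyl chloride, C[Si](C)(Cl)C(C)(C)C
Why: Deprotonation of the doubly activated CH2 gives the extended, symmetrical dienolate, and O-silylation (ester-enolate silylation) gives the silyl ketene acetal with an E central alkene. Inverse addition at low temperature suppresses Michael self-condensation.

Step 3
Reactants: 2 2-methoxy-6-methyl-1,4-benzoquinone; 4 methyl (2E)-5-(tert-butyldimethylsilyloxy)-5-methoxypenta-2,4-dienoate
Product: 7 trans-fused trione ester (C1/C6/C9 ketones; C2=C3; 8-methoxy-C7=C8; 10-methyl; equatorial 4-CO2Me; 5-H on the H face), via ketal cycloadduct 5 (not isolated), via cis-fused trione 6 (not isolated)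
Conditions: (S)-BINOL (12 mol%), TiCl2(O-i-Pr)2 (10 mol%), 4 Å MS, toluene, −78 → −40 °C; then 1 M HCl, THF, 0 °C; then DBU (0.2 equiv), CH2Cl2, 0 °C → rt
Reagents that add atoms: water, O (ketal hydrolysis; may supply the C1 carbonyl oxygen)
Why: The tetravalent titanium centre should chelate O9 and the C8 methoxy oxygen of 2, which makes C5 (β to C9 through C10=C5) the most electrophilic carbon, whereas a monodentate Lewis acid would bind the more basic, unhindered C6 oxygen and polarise the alkene the wrong way. The donor terminus of 4 (future C4) bonds to C5 ahead of the C1–C10 bond in a concerted, asynchronous, endo [4+2] cycloaddition, which is the mode of closure of ring A; the closest known reaction type is the binaphthol–titanium-catalysed Diels–Alder reaction of 2-alkoxy-1,4-benzoquinones with oxygenated dienes. The methoxy-bearing alkene C7=C8 is a vinylogous ester and should stay inert, so site selectivity rests on the substrate and regioselectivity on the chelate. C10 is the only centre the catalyst must set: the binaphtholate covers one face of the chelated quinone and the diene adds to the other, and the (R)-ligand is used instead if the sense proves opposite. Dilute acid collapses the mixed ketal of 5 to the C1 ketone of 6 with loss of methanol and silanol, and the angular methyl rules out aromatisation of the adduct. C5 (α to the C6 carbonyl) and C4 (γ to the C1 enone, α to the ester) are then equilibrated by catalytic DBU, which should give the trans fusion and the equatorial ester of 7 under thermodynamic control. The base must be non-nucleophilic because C1 and C9 form a non-enolisable 1,3-diketone across C10 that hydroxide or alkoxide would open by retro-Claisen cleavage. The step needs enantiofacial control and a ring closure faster than silyl transfer after the first bond, which the bulky silyl group, the non-polar solvent and the low temperature are meant to secure.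

Step 4
Reactants: 7 trans-fused trione ester
Product: 8 saturated-ring-A trione ester (C1/C6/C9 ketones; 8-methoxy-C7=C8; equatorial 4-CO2Me; trans fusion)
Conditions: H2 (1 atm), 5% Pd/C, EtOAc, rt, stopped after 1 equiv
Reagents that add atoms: none
Why: Heterogeneous hydrogenation of the unhindered cis-disubstituted enone alkene. The trisubstituted, donor-substituted C7=C8 should react far more slowly, and no stereocentre is created.

Step 5
Reactants: 8 saturated-ring-A trione ester
Product: 10 diol enone (C8 ketone; C6=C7; 9-OH; equatorial 1-OH on the methyl face; equatorial 4-CO2Me), via enol ether triol 9 (not isolated)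
Conditions: NaBH4 (5 equiv), CeCl3·7H2O (3 equiv), MeOH/THF, −40 °C → rt; then 1 M HCl, THF/H2O, rt
Reagents that add atoms: water, O
Why: Luche 1,2-reduction of all three ketones spares the ester. At C1 hydride enters axially from the H face, because the equatorial path is blocked by the axial C20 and the peri C9 carbonyl, which sets the equatorial C1 hydroxyl on the methyl face. Acid then effects the Stork–Danheiser-type transposition: ionisation at C6 (vinylogous to the methoxy group), water at C8 and loss of methanol give the C8 ketone and C6=C7, and the C9 hydroxyl stays because its ionisation has no such assistance.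

Step 6
Reactants: 10 diol enone
Product: 11 hydroxy enone (C8 ketone; C6=C7; C9 methylene; equatorial 1-OH)
Conditions: SmI2 (2.5 equiv), THF/MeOH, −78 °C
Reagents that add atoms: none
Why: Samarium diiodide reduction of an α-heterosubstituted ketone: the ketyl expels the samarium-bound C9 hydroxide and the resulting enolate is protonated by methanol. The C1 hydroxyl is not α to a carbonyl and is untouched.

Step 7
Reactants: 11 hydroxy enone
Product: 12 silyloxy enone (1-O-tert-butyldimethylsilyl ether of 11)
Conditions: t-BuMe2SiOTf, 2,6-lutidine, CH2Cl2, −78 → 0 °C
Reagents that add atoms: tert-butyldimethylsilyl trifluoromethanesulfonate, C[Si](C)(OS(=O)(=O)C(F)(F)F)C(C)(C)C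
Why: Silyl triflate silylation of a hindered secondary alcohol. With the weak base and low temperature the enone should not be enol-silylated.

Step 8
Reactants: 13 (E)-3-methylpent-2-en-4-yn-1-ol
Product: 14 (E)-3-methylpenta-2,4-dien-1-ol
Conditions: H2 (1 atm), Pd/CaCO3–Pb(OAc)2, quinoline, EtOAc/hexane, 0 °C
Reagents that add atoms: none
Why: Semi-hydrogenation of the terminal alkyne over poisoned palladium; the trisubstituted alkene and its E geometry are not involved.

Step 9
Reactants: 14 (E)-3-methylpenta-2,4-dien-1-ol
Product: 15 (3E)-5-bromo-3-methylpenta-1,3-diene
Conditions: PBr3 (0.4 equiv), pyridine (cat.), Et2O, −20 → 0 °C; used at once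
Reagents that add atoms: phosphorus tribromide, BrP(Br)Br
Why: Bromination of a primary allylic alcohol through its phosphite ester; the conjugated primary bromide is also the thermodynamically preferred allylic isomer.

Step 10
Reactants: 12 silyloxy enone; 15 (3E)-5-bromo-3-methylpenta-1,3-diene
Product: 16 C9-dienylated enone (C8 ketone; C6=C7; 1-OSi; equatorial 4-CO2Me; epimer shown has the chain on the H face)
Conditions: LiN(i-Pr)2 (1.05 equiv), THF, −78 °C; then 15, DMPU, −78 → −20 °C
Reagents that add atoms: none
Why: Kinetic α′-deprotonation of the enone gives the cross-conjugated C8–C9 enolate (C9 is the only sp3 α-carbon, and the ester and γ protons are slower), which is alkylated by the allylic bromide. The pentadienyl unit has its methyl on the central carbon, so attack at either terminus gives the same constitution. Attack anti to C20 is expected to place the chain mainly on the H face, which step 11 corrects.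

Step 11
Reactants: 16 C9-dienylated enone
Product: 18 saturated C8 ketone with equatorial C9 chain (9-H on the H face), via axial-chain ketone 17 (not isolated)
Conditions: LiBH(s-Bu)3 (1.1 equiv), THF, −78 °C; MeOH; then NaOMe (0.3 equiv), MeOH, rt
Reagents that add atoms: none
Why: Conjugate hydride addition to a β-unsubstituted cyclohexenone leaves the isolated diene alone. Methoxide then equilibrates C9 (α to the ketone) to the epimer with the equatorial chain, which frees the axial position from its syn-axial contacts with 1-H, 5-H and 7-H.

Step 12
Reactants: 18 saturated C8 ketone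
Product: 19 8(17)-methylene ester (equatorial 4-CO2Me; 1-OSi)
Conditions: Ph3PCH3Br (3 equiv), KOt-Bu (2.8 equiv), THF, rt → 60 °C
Reagents that add atoms: methyltriphenylphosphonium bromide, C[P+](c1ccccc1)(c1ccccc1)c1ccccc1.[Br-]
Why: Wittig methylenation of a hindered ketone. The ester is inert to the ylide, and any enolisation at C9 returns the same thermodynamic epimer.

Step 13
Reactants: 19 8(17)-methylene ester
Product: 20 C4-methylated ester (equatorial 18-CH3; axial CO2Me on the methyl face)
Conditions: LiN(i-Pr)2 (1.5 equiv), THF, −78 → 0 °C; then MeI, DMPU, −78 → 0 °C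
Reagents that add atoms: iodomethane, CI
Why: Ester-enolate alkylation: the axial C20 blocks the axial approach to C4 (1,3-diaxial), so the methyl should enter equatorially and push the ester into the axial position on the methyl face.

Step 14
Reactants: 20 C4-methylated ester
Product: 21 C1 alcohol (equatorial 1-OH on the methyl face)
Conditions: HF·pyridine, pyridine, THF, 0 °C → rt
Reagents that add atoms: none
Why: Buffered fluoride cleavage of the Si–O bond with retention at C1; the triene and the hindered tertiary ester do not react.

Step 15
Reactants: 21 C1 alcohol
Product: 22 target (methyl 1-acetoxy-ent-labda-8(17),12E,14-trien-19-oate type, acetate cis to C20)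
Conditions: Ac2O, DMAP (cat.), pyridine, rt
Reagents that add atoms: acetic anhydride, CC(=O)OC(C)=O
Why: DMAP-catalysed acylation of a secondary alcohol; no stereocentre is touched.

## Compound list

1 | 2-methoxy-6-methylphenol | Cc1cccc(OC)c1O | starting material
2 | 2-methoxy-6-methyl-1,4-benzoquinone | CC1=CC(=O)C=C(OC)C1=O | intermediate
3 | dimethyl (E)-glutaconate | COC(=O)C/C=C/C(=O)OC | starting material
4 | methyl (2E)-5-(tert-butyldimethylsilyloxy)-5-methoxypenta-2,4-dienoate | COC(=O)/C=C/C=C(OC)O[Si](C)(C)C(C)(C)C | intermediate
5 | cis-fused cycloadduct with C1 methyl silyl ketal (4-H, 5-H and C20 on one face; C1 undefined) | O=C1C(OC)=CC(=O)[C@@H]2[C@@]1(C)C(OC)(O[Si](C)(C)C(C)(C)C)C=C[C@@H]2C(=O)OC | intermediate (not isolated)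
6 | cis-fused 1,6,9-trione (C2=C3; 8-OMe-C7=C8; 4-CO2Me) | O=C1C(OC)=CC(=O)[C@@H]2[C@@]1(C)C(=O)C=C[C@@H]2C(=O)OC | intermediate (not isolated)
7 | trans-fused 1,6,9-trione (C2=C3; 8-OMe-C7=C8; equatorial 4-CO2Me; 5-H on the H face) | O=C1C(OC)=CC(=O)[C@H]2[C@@]1(C)C(=O)C=C[C@@H]2C(=O)OC | intermediate
8 | 2,3-dihydro derivative of 7 | O=C1C(OC)=CC(=O)[C@H]2[C@@]1(C)C(=O)CC[C@@H]2C(=O)OC | intermediate
9 | 1,6,9-triol with 8-OMe-C7=C8 enol ether (1-OH and 9-OH on the methyl face equatorial, 6-OH on the methyl face axial) | O[C@@H]1C(OC)=C[C@H](O)[C@H]2[C@@]1(C)[C@@H](O)CC[C@@H]2C(=O)OC | intermediate (not isolated)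
10 | 1,9-dihydroxy-8-oxo-6-ene ester | O[C@@H]1C(=O)C=C[C@H]2[C@@]1(C)[C@@H](O)CC[C@@H]2C(=O)OC | intermediate
11 | 1-hydroxy-8-oxo-6-ene ester | C1C(=O)C=C[C@H]2[C@@]1(C)[C@@H](O)CC[C@@H]2C(=O)OC | intermediate
12 | 1-(tert-butyldimethylsilyloxy)-8-oxo-6-ene ester | C1C(=O)C=C[C@H]2[C@@]1(C)[C@@H](O[Si](C)(C)C(C)(C)C)CC[C@@H]2C(=O)OC | intermediate
13 | (E)-3-methylpent-2-en-4-yn-1-ol | C#C/C(C)=C/CO | starting material
14 | (E)-3-methylpenta-2,4-dien-1-ol | C=C/C(C)=C/CO | intermediate
15 | (3E)-5-bromo-3-methylpenta-1,3-diene | C=C/C(C)=C/CBr | intermediate
16 | 9-[(2E)-3-methylpenta-2,4-dienyl]-1-silyloxy-8-oxo-6-ene ester (chain on the H face; the other C9 epimer converges) | C=C/C(C)=C/C[C@H]1C(=O)C=C[C@H]2[C@@]1(C)[C@@H](O[Si](C)(C)C(C)(C)C)CC[C@@H]2C(=O)OC | intermediate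
17 | saturated C8 ketone with axial C9 chain | C=C/C(C)=C/C[C@H]1C(=O)CC[C@H]2[C@@]1(C)[C@@H](O[Si](C)(C)C(C)(C)C)CC[C@@H]2C(=O)OC | intermediate (not isolated)
18 | saturated C8 ketone with equatorial C9 chain (9-H on the H face) | C=C/C(C)=C/C[C@@H]1C(=O)CC[C@H]2[C@@]1(C)[C@@H](O[Si](C)(C)C(C)(C)C)CC[C@@H]2C(=O)OC | intermediate
19 | 8(17)-methylene, 1-silyloxy, equatorial 4-CO2Me (4-H on the methyl face) | C=C/C(C)=C/C[C@@H]1C(=C)CC[C@H]2[C@@]1(C)[C@@H](O[Si](C)(C)C(C)(C)C)CC[C@@H]2C(=O)OC | intermediate
20 | 1-silyloxy triene with quaternary C4 (equatorial CH3, axial CO2Me) | C=C/C(C)=C/C[C@@H]1C(=C)CC[C@H]2[C@@]1(C)[C@@H](O[Si](C)(C)C(C)(C)C)CC[C@@]2(C)C(=O)OC | intermediate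
21 | 1-hydroxy triene ester | C=C/C(C)=C/C[C@@H]1C(=C)CC[C@H]2[C@@]1(C)[C@@H](O)CC[C@@]2(C)C(=O)OC | intermediate
22 | CNP0235031.1, 1-acetoxy triene methyl ester (1S,4R,5S,9R,10S) | C=C/C(C)=C/C[C@@H]1C(=C)CC[C@H]2[C@@]1(C)[C@@H](OC(C)=O)CC[C@@]2(C)C(=O)OC | target

## Step count and least certain steps

Total: 15 steps. Longest linear sequence: 12 steps (1, 3, 4, 5, 6, 7, 10, 11, 12, 13, 14, 15). Steps 2, 8 and 9 are side branches.

**Step 3 (key step).**
- What may go wrong: ring closure may lose to silyl transfer after the first C–C bond, which would lead to conjugate addition and aromatisation. The uncatalysed background cycloaddition of this very electron-rich diene may erode enantiofacial control. Epimerisation at C5 may be incomplete, or the base may move the C2=C3 alkene.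
- Fallback: the uncatalysed cycloaddition of 2 and 4 in toluene at rt relies only on the innate polarisation of 2 (the C9 carbonyl is not conjugated to the methoxy group, so C5 is the most electrophilic carbon). After the same acid and DBU treatment it should give racemic material, that is 5, 6 and 7 together with the enantiomeric ketal cycloadduct F1, the enantiomeric cis-fused trione F2 and the enantiomeric trans-fused trione F3. 7 is then separated from F3 by preparative chromatography on a chiral stationary phase. The fallback sets out from 2 and 4 and returns at 7.

**Step 6.**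
- What may go wrong: the conjugated enone may be reduced (1,4-reduction or reductive dimerisation) faster than the samarium-bound hydroxide leaves.
- Fallback: from 10, acetylation (Ac2O, DMAP, pyridine) gives the 1,9-diacetate F4. Zn in AcOH at 80 °C removes the α-acetoxy group and gives the 1-acetoxy enone F5, and K2CO3 in MeOH returns 11.

**Step 10.**
- What may go wrong: C-alkylation at the neopentyl C9, which is peri to the silyloxy group, may be slow. That leaves time for proton transfer with polyalkylation and for allylic isomerisation or decay of the labile pentadienyl bromide.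
- Fallback: from 13, PBr3 gives the more robust (E)-5-bromo-3-methylpent-3-en-1-yne F6. The lithium enolate of 12 is alkylated with it to give the enynyl enone F7, and semi-hydrogenation over Pd/CaCO3–Pb(OAc)2 with quinoline returns to the route at 16.

**Step 13.**
- What may go wrong: enolisation of the hindered axial C4–H may be incomplete, and the amide base may instead deprotonate the C11 methylene next to the diene and scramble the side chain.
- Fallback: from 19, i-Bu2AlH gives the C19 alcohol F8 and Dess–Martin periodinane the aldehyde F9. The more acidic aldehyde is methylated with KOt-Bu and MeI from the same equatorial side to give the 4-methyl aldehyde F10. NaClO2, NaH2PO4 and 2-methyl-2-butene give the acid F11, and Me3SiCHN2 in MeOH returns to the route at 20.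

**Step 4.**
- What may go wrong: over-reduction, with loss of the C7=C8 enol ether alkene on the palladium surface.
- Fallback: conjugate hydride delivery with [(Ph3P)CuH]6 in toluene/H2O, which attacks only the unhindered β-carbon C3, from 7 to 8. No new compound arises (F0).

Further compounds
F1 | step 3 | enantiomer of ketal cycloadduct 5 | O=C1C(OC)=CC(=O)[C@H]2[C@]1(C)C(OC)(O[Si](C)(C)C(C)(C)C)C=C[C@H]2C(=O)OC
F2 | step 3 | enantiomer of cis-fused trione 6 | O=C1C(OC)=CC(=O)[C@H]2[C@]1(C)C(=O)C=C[C@H]2C(=O)OC
F3 | step 3 | enantiomer of trans-fused trione 7 | O=C1C(OC)=CC(=O)[C@@H]2[C@]1(C)C(=O)C=C[C@H]2C(=O)OC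
F0 | step 4 | none | none
F4 | step 6 | 1,9-diacetoxy-8-oxo-6-ene ester | CC(=O)O[C@@H]1C(=O)C=C[C@H]2[C@@]1(C)[C@@H](OC(C)=O)CC[C@@H]2C(=O)OC
F5 | step 6 | 1-acetoxy-8-oxo-6-ene ester | C1C(=O)C=C[C@H]2[C@@]1(C)[C@@H](OC(C)=O)CC[C@@H]2C(=O)OC
F6 | step 10 | (E)-5-bromo-3-methylpent-3-en-1-yne | C#C/C(C)=C/CBr
F7 | step 10 | 9-[(E)-3-methylpent-2-en-4-ynyl]-1-silyloxy-8-oxo-6-ene ester | C#C/C(C)=C/C[C@H]1C(=O)C=C[C@H]2[C@@]1(C)[C@@H](O[Si](C)(C)C(C)(C)C)CC[C@@H]2C(=O)OC
F8 | step 13 | C19 primary alcohol of 19 | C=C/C(C)=C/C[C@@H]1C(=C)CC[C@H]2[C@@]1(C)[C@@H](O[Si](C)(C)C(C)(C)C)CC[C@@H]2CO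
F9 | step 13 | C19 aldehyde | C=C/C(C)=C/C[C@@H]1C(=C)CC[C@H]2[C@@]1(C)[C@@H](O[Si](C)(C)C(C)(C)C)CC[C@@H]2C=O
F10 | step 13 | 4-methyl C19 aldehyde (axial CHO) | C=C/C(C)=C/C[C@@H]1C(=C)CC[C@H]2[C@@]1(C)[C@@H](O[Si](C)(C)C(C)(C)C)CC[C@@]2(C)C=O
F11 | step 13 | 4-methyl C19 carboxylic acid | C=C/C(C)=C/C[C@@H]1C(=C)CC[C@H]2[C@@]1(C)[C@@H](O[Si](C)(C)C(C)(C)C)CC[C@@]2(C)C(=O)O
A1 | alternative 1 | methyl (6E,10E)-12-acetoxy-5-(tert-butyldimethylsilyloxy)-2,6,10-trimethyl-3-oxododeca-6,10-dienoate | COC(=O)C(C)C(=O)C[C@@H](O[Si](C)(C)C(C)(C)C)/C(C)=C/CC/C(C)=C/COC(C)=O
A2 | alternative 1 | methyl 11-acetoxy-1-(tert-butyldimethylsilyloxy)-3-oxo-12,13,14,15,16-pentanorlabd-8(17)-en-19-oate (axial 1-OSi) | CC(=O)OC[C@@H]1C(=C)CC[C@H]2[C@@]1(C)[C@H](O[Si](C)(C)C(C)(C)C)CC(=O)[C@@]2(C)C(=O)OC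
A3 | alternative 2 | dimethyl 3-methyl-4-oxocyclohex-2-ene-1,1-dicarboxylate | COC(=O)C1(C(=O)OC)C=C(C)C(=O)CC1
A4 | alternative 2 | trimethyl(vinyloxy)silane | C=CO[Si](C)(C)C
A5 | alternative 2 | (E)-5-(4-methoxybenzyloxy)pent-2-enyl methyl carbonate | COC(=O)OC/C=C/CCOCc1ccc(OC)cc1
A6 | alternative 2 | dimethyl 3-[5-(4-methoxybenzyloxy)pent-1-en-3-yl]-3-methyl-4-oxo-2-(2-oxoethyl)cyclohexane-1,1-dicarboxylate | COc1ccc(COCC[C@H](C=C)[C@]2(C)C(=O)CCC(C(=O)OC)(C(=O)OC)[C@H]2CC=O)cc1
A7 | alternative 3 | methyl 7-(tert-butyldimethylsilyloxy)-1-hydroxy-4,7a-dimethyl-1-(oxiran-2-yl)octahydro-1H-indene-4-carboxylate (trans-hydrindane) | C1O[C@@H]1[C@@]2(O)CC[C@H]3[C@@]2(C)[C@@H](O[Si](C)(C)C(C)(C)C)CC[C@@]3(C)C(=O)OC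
A8 | alternative 3 | methyl 1-(tert-butyldimethylsilyloxy)-11-hydroxy-8-oxo-12,13,14,15,16,17-hexanorlabdan-19-oate | OC[C@@H]1C(=O)CC[C@H]2[C@@]1(C)[C@@H](O[Si](C)(C)C(C)(C)C)CC[C@@]2(C)C(=O)OC
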